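## Structural features

The target is a β-resorcylic acid (2,4-dihydroxybenzoic acid, ring atoms C1–C6, carboxyl on C1). Its only ring is the benzene ring, which is joined through the C6–C1' bond to an unbranched thirteen-carbon chain C1'–C13'. The chain carries two secondary acetates: one at C2' (S, homobenzylic) and one at C12' (R, next to the terminal methyl C13'). Nine methylene groups (C3'–C11') separate them, so neither stereocentre can direct the other and each must be set absolutely.

The fragile parts are the free salicylic-type acid and the acetates. The acid can lose carbon dioxide on heating or in acid, and it can close onto C2' with loss of acetic acid to a 3,4-dihydroisocoumarin. The acetates do not tolerate base or strong nucleophiles. The electron-rich resorcinol ring is sensitive to electrophiles and oxidants.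

The real difficulty is therefore the absolute control of two remote carbinol centres, plus placing chain and carboxyl group ortho to each other on a 3,5-dioxygenated ring. The feature exploited is that C2' and C12' are each a carbinol flanked by a one-carbon terminus (C1' carrying the ring, C13' carrying only hydrogen). They have the same spatial sense, and the S/R difference is only a matter of CIP ranking. C1'–C13' therefore maps onto a C2-symmetric (2S,12S)-bis-epoxide, which in turn comes from a seven-carbon dinucleophile (C4'–C10') and two copies of one three-carbon chiral epoxide.

## Logic of the disconnections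

**14 to 13.** The two phenolic O–CH2Ph bonds are cut last. The free acid with two free phenols is the most sensitive form of the molecule, so it is revealed in a neutral final step. The gain is that all earlier chemistry runs on a robust bis-ether. The demand is that the cleavage spares the acetates and the homobenzylic C2'–O bond, which hydrogenolysis does because that bond is not benzylic.

**13 to 12 to 10.** First the carboxyl oxidation level is lowered to the aldehyde, then the ring C1–CHO bond is cut (11 is the transient iminium form of 12). C1 is the position ortho to the chain and para to an ether oxygen, the most accessible activated site of 10. The gain is a symmetric 5-alkylresorcinol diether with two equivalent reactive positions. The demand is that the electrophile choose this site over the position between the two ethers, and that the oxidation not chlorinate the ring.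

**10 to 9.** Both acetate C–O bonds are cut. The acetates belong to the target and are put on both carbinols at once, where they also mask the hydroxyls during formylation. The demand is only that nothing else in 9 be acylable, which the benzyl ethers guarantee.

**9 to 8.** The C13'–H bond is cut, so the methyl carbinol becomes a terminal epoxide plus hydride. This traces C12' to an epoxide carbon of the same spatial sense as C2' and exposes the hidden symmetry. The demand is hydride attack at the CH2 terminus only.

**8 to 5 and 7 (from 6).** The ring C6–C1' bond is cut between an aryl nucleophile and an epoxide CH2. The arene becomes a simple aryl halide and the chain becomes the C2-symmetric 5. The price is mono-functionalisation of two identical ends, which must be handled statistically with an excess of 5 that is recovered.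

**5 to 4.** The two terminal epoxide C–O bonds are cut to chlorohydrins. This only requires a base-mediated closure that leaves the carbinol C–O bonds untouched.

**4 to 2 and two molecules of 3.** The C3'–C4' and C10'–C11' bonds are cut. All thirteen chain carbons and both stereocentres then come from one dinucleophile and one enantiomer of a cheap C3 epoxide. The demand is attack at the ring CH2 of 3 only, at both ends, without touching the CH2Cl group or the stereocentre.

**2 to 1.** The two C–Mg bonds are cut back to the dibromide. The demand is clean double insertion without coupling.

## Other disconnections considered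

**Alternative 1:** The cut removes the ring bonds C1–C2 and C5–C6. C2–C5 with both oxygens would come from 1-methoxy-1,3-bis(trimethylsilyloxy)buta-1,3-diene A2. C1, C6, the ester and the whole chain would come from benzyl (5S,15R)-5,15-diacetoxyhexadec-2-ynoate A1. In the forward step the nucleophilic CH2 terminus of A2 would bond to the β-carbon of A1 (future C6) and the acetal carbon to the α-carbon (future C1). Loss of the silyl methyl ether and desilylation on acidic work-up would aromatise the adduct to benzyl 6-[(2S,12R)-2,12-diacetoxytridecyl]-2,4-dihydroxybenzoate A3, one hydrogenolysis away from 14.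
- In its favour: the substitution pattern follows from polarity matching, the phenols emerge free, and no formylation or oxidation is needed. On ring regiochemistry and end-game length (two steps from A1 against four from 9) it is better than the chosen plan.
- Against it: a β-alkyl ynoate is a weak dienophile, and A2 is sensitive to heat and moisture. Forcing conditions invite silyl migration in A2 and elimination of the acetoxy group that sits β to the propargylic CH2 of A1.
- Comparison: A1 still needs both stereocentres and two differentiated chain ends, so the chain problem solved by step 2 remains and a propiolate unit replaces the aryl group. Overall step count is equal at best and stereocontrol is equal. A thermal cycloaddition–elimination on an unactivated partner is mechanistically less predictable than the copper-mediated SN2 openings used here.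

**Alternative 2:** The cut is the ring bond C1–C6, which unfolds the arene into a linear tetraketide. In the forward step 6-[(6S,16R)-6,16-bis(tert-butyldimethylsilyloxy)-2,4-dioxoheptadecyl]-2,2-dimethyl-4H-1,3-dioxin-4-one A4 would undergo thermal cycloreversion to an acylketene. The ester-forming alcohol would trap it as benzyl (9S,19R)-9,19-bis(tert-butyldimethylsilyloxy)-3,5,7-trioxoicosanoate A5. A mild carbonate base would then effect the aldol closure between the methylene next to the ester (future C1) and the distal ketone (future C6), and dehydration and enolisation would give benzyl 6-[(2S,12R)-2,12-bis(tert-butyldimethylsilyloxy)tridecyl]-2,4-dihydroxybenzoate A6.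
- In its favour: the ring pattern is fixed by construction, the aromatisation is mild, and no electrophilic substitution is needed. On aromatic regiochemistry it is better than the chosen plan.
- Against it: A4 requires two C-acylations onto a chain acid that already holds both stereocentres. The ketone destined to become C6 has a silyloxy group β to it in A5, so base-induced elimination competes with the aldol. Closure through oxygen to a pyranone is another possible folding. The silyl ethers of A6 must be exchanged for acetates while two phenols are free, which costs extra protection or selective deacylation steps.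
- Comparison: stereochemical security is equal, since the chain centres are spectators in both plans. Step count and protecting-group economy are worse than in the chosen plan.

**Alternative 3:** The cut removes the ring bonds C3–C4 and C5–C6. Benzyl 4-(benzyloxy)-6-[(2S,12R)-2,12-diacetoxytridecyl]-2-oxo-2H-pyran-5-carboxylate A7 would supply C1, C2, C3 and C6 with the ester, one ether and the chain. 1,1-Bis(trimethylsilyloxy)ethene A8 would supply C4 with its oxygen and C5. In the forward step the CH2 terminus of A8 would add to C6 of A7 (β to the ester), the acetal carbon would bond to C3, and the bridged lactone would aromatise by decarboxylation and loss of silanol to benzyl 2-(benzyloxy)-6-[(2S,12R)-2,12-diacetoxytridecyl]-4-hydroxybenzoate A9. Hydrogenolysis would then give 14.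
- In its favour: the carboxyl carbon is present from the start and the substitution pattern is dictated by the pyrone. The finishing hydrogenolysis is the same kind of step as step 9 (equal), and the end game is two steps shorter than the chosen one (better).
- Against it: the 4-alkoxy group lowers the electron demand of the pyrone. The new bond must form at the fully substituted C6. The C1' methylene of A7 is vinylogously acidic with an acetoxy leaving group at C2'. A7 must be built from a chain-bearing β-keto ester, which adds steps. The differentiation of the two phenols in A9 is of no use for 14.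
- Comparison: ring regiochemistry is better and stereocontrol is equal. Robustness of the key step and total step count are worse than in the chosen plan, because the chain with both stereocentres must still be made first.

Key step: step 2

**Remarks before the steps**

- Assumption: primed locants C1'–C13' count the chain from the ring, and unprimed C1–C6 the benzene ring with the carboxyl on C1 and the chain on C6. Compounds 1, 3 and 6 are taken as purchasable.
- Structure check: the descriptors were re-derived along the route. S in 3 gives S,S in 4 and 5, S at C2' after arylation, and R at C12' once C13' is a methyl group. No structure needed correction.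
- Design refinements:
  - The seven-carbon double Grignard reagent is kept as the precursor. It is titrated and added to a slight excess of 3, so that each carbanion end meets fresh epoxide.
  - The mono-arylation uses a threefold excess of 5 that is recovered.
  - The hydride step uses a LiAlH4 solution, so that no pyrophoric trialkylborane by-product arises.
  - The route needs no organolithium reagent, no carbon monoxide and no pressurised hydrogen.

## Route

Step 1
Reactants: 1 1,7-dibromoheptane
Product: 2 heptane-1,7-diylbis(magnesium bromide), kept as a titrated THF solution
Conditions: Mg turnings (3 equiv, I2 crystal), THF, slow addition at 35–45 °C, then rt; titration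
Reagents that add atoms: magnesium, [Mg]
Why: Grignard formation by insertion of zerovalent magnesium into both primary C–Br bonds; with seven carbons between the halides ring closure is slow, and slow addition under dilution keeps Wurtz coupling down.

Step 2
Reactants: 2 heptane-1,7-diylbis(magnesium bromide); 3 (S)-epichlorohydrin, (2S)-2-(chloromethyl)oxirane (two molecules react)
Product: 4 (2S,12S)-1,13-dichlorotridecane-2,12-diol
Conditions: 2 added to 3 (2.3 equiv), CuI (10 mol %), THF, −40 → −20 °C; sat. aq. NH4Cl, 0 °C
Reagents that add atoms: none
Why: Each C–Mg terminus of 2 transmetalates to monovalent copper, and the resulting alkylcuprate attacks the unsubstituted ring carbon of 3 in an SN2 manner (oxidative addition to a trivalent copper alkyl, then reductive elimination), which forms C3'–C4' and C10'–C11' and leaves the bromomagnesium alkoxide of a chlorohydrin at each end. The closest known reaction type is the copper-catalysed opening of epichlorohydrin by a simple Grignard reagent at the epoxide CH2, applied here at both ends of one chain. No ring is closed. No stereocentre is created: the carbinol carbon of 3 is a spectator, and because CH2Cl still outranks the new alkyl branch both centres keep the S descriptor. The selectivity needed is site selectivity among ring CH2, ring CH and CH2Cl; the soft cuprate goes to the least hindered carbon of the strained ring, copper catalysis outruns opening by bromide ion, and the primary chloride is a poorer electrophile than the epoxide at −40 °C. Keeping the mixture cold until the quench stops the alkoxide from closing to an epoxide that would accept a second carbanion, and adding 2 to a small excess of 3 lets each end meet fresh 3. As both ends are identical only one stereoisomer can form, and chain-terminated mono-adducts lack one hydroxyl group and should be removed easily by crystallisation or chromatography.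

Step 3
Reactants: 4 (2S,12S)-1,13-dichlorotridecane-2,12-diol
Product: 5 (2S,12S)-1,2:12,13-diepoxytridecane, (2S,2'S)-2,2'-(nonane-1,9-diyl)bis(oxirane)
Conditions: NaOH (2 M aq., 5 equiv), THF, 0 °C → rt
Reagents that add atoms: none
Why: Double intramolecular Williamson etherification (3-exo-tet displacement of each primary chloride by the neighbouring alkoxide); the C–O bonds at the stereocentres are not broken, so both stay S.

Step 4
Reactants: 5 (2S,12S)-1,2:12,13-diepoxytridecane (3 equiv); 6 1,3-bis(benzyloxy)-5-bromobenzene
Product: 8 (2S)-1-[3,5-bis(benzyloxy)phenyl]-11-[(2S)-oxiran-2-yl]undecan-2-ol, via 3,5-bis(benzyloxy)phenylmagnesium bromide 7 (not isolated)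
Conditions: 6, Mg (I2 crystal), THF, 50 °C; then added to 5 (3 equiv), CuI (10 mol %), THF, −30 → 0 °C; aq. NH4Cl; excess 5 recovered by chromatography
Reagents that add atoms: none
Why: Grignard formation followed by copper-catalysed SN2 opening of one terminal epoxide at its CH2 forms the ring–C1' bond and leaves C2' untouched (S). The threefold excess of 5 should keep double arylation statistically minor, and 5, 8 and the doubly opened diol differ by one hydroxyl group each and should separate readily.

Step 5
Reactants: 8 (2S)-1-[3,5-bis(benzyloxy)phenyl]-11-[(2S)-oxiran-2-yl]undecan-2-ol
Product: 9 (2S,12R)-1-[3,5-bis(benzyloxy)phenyl]tridecane-2,12-diol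
Conditions: LiAlH4 (1 M in THF, 1.5 equiv), THF, 0 °C → rt; H2O, 15% aq. NaOH, H2O
Reagents that add atoms: none
Why: SN2 reduction of the terminal epoxide by hydride at the CH2 carbon turns it into the C13' methyl group. The C12'–O bond is not broken, and the descriptor changes from S to R only because the chain now outranks methyl; the free hydroxyl merely consumes one hydride.

Step 6
Reactants: 9 (2S,12R)-1-[3,5-bis(benzyloxy)phenyl]tridecane-2,12-diol
Product: 10 (2S,12R)-1-[3,5-bis(benzyloxy)phenyl]tridecane-2,12-diyl diacetate
Conditions: Ac2O, pyridine, DMAP (cat.), CH2Cl2, rt
Reagents that add atoms: acetic anhydride, CC(=O)OC(C)=O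
Why: Nucleophile-catalysed O-acylation of both secondary alcohols without touching either stereocentre; the acetates are the groups of the target and also mask the hydroxyls for the formylation.

Step 7
Reactants: 10 (2S,12R)-1-[3,5-bis(benzyloxy)phenyl]tridecane-2,12-diyl diacetate
Product: 12 (2S,12R)-1-[3,5-bis(benzyloxy)-2-formylphenyl]tridecane-2,12-diyl diacetate, via aryliminium chloride 11 (not isolated)
Conditions: POCl3 (1.5 equiv), DMF, 0 → 60 °C; aq. NaOAc, rt
Reagents that add atoms: N,N-dimethylformamide, CN(C)C=O; water, O
Why: Vilsmeier–Haack formylation: the chloroiminium ion attacks the ring position ortho to the chain and para to a benzyloxy group, the site between the two ethers being doubly flanked and the disfavoured one in 5-alkylresorcinol diethers. Hydrolysis of iminium salt 11 gives the aldehyde, and acetates and benzyl ethers tolerate the reagent.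

Step 8
Reactants: 12 (2S,12R)-1-[3,5-bis(benzyloxy)-2-formylphenyl]tridecane-2,12-diyl diacetate
Product: 13 2,4-bis(benzyloxy)-6-[(2S,12R)-2,12-diacetoxytridecyl]benzoic acid
Conditions: NaClO2, NaH2PO4, 2-methyl-2-butene (excess), t-BuOH/THF/H2O, 0 °C → rt
Reagents that add atoms: sodium chlorite, [Na+].[O-]Cl=O
Why: Pinnick oxidation: chlorous acid adds to the aldehyde and fragments to the acid and hypochlorous acid, which the alkene traps before it can chlorinate the electron-rich ring; acetates and benzyl ethers are inert in the weakly acidic buffer.

Step 9
Reactants: 13 2,4-bis(benzyloxy)-6-[(2S,12R)-2,12-diacetoxytridecyl]benzoic acid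
Product: 14 2,4-dihydroxy-6-[(2S,12R)-2,12-diacetoxytridecyl]benzoic acid (CNP0203944.3)
Conditions: H2 (1 atm), 10% Pd/C, EtOAc, rt; filtration, evaporation below 30 °C
Reagents that add atoms: none
Why: Hydrogenolysis of the two aryl benzyl ethers over Pd/C; the C2'–O acetate is homobenzylic and not cleaved, the esters and the acid survive, and neutral cold isolation avoids decarboxylation and lactonisation.

## Compound list

1 | 1,7-dibromoheptane | BrCCCCCCCBr | starting material
2 | heptane-1,7-diylbis(magnesium bromide) | Br[Mg]CCCCCCC[Mg]Br | intermediate
3 | (S)-epichlorohydrin, (2S)-2-(chloromethyl)oxirane | ClC[C@@H]1CO1 | starting material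
4 | (2S,12S)-1,13-dichlorotridecane-2,12-diol | ClC[C@@H](O)CCCCCCCCC[C@@H](CCl)O | intermediate
5 | (2S,12S)-1,2:12,13-diepoxytridecane | C1O[C@H]1CCCCCCCCC[C@H]1CO1 | intermediate
6 | 1,3-bis(benzyloxy)-5-bromobenzene | Brc1cc(OCc2ccccc2)cc(OCc2ccccc2)c1 | starting material
7 | 3,5-bis(benzyloxy)phenylmagnesium bromide | Br[Mg]c1cc(OCc2ccccc2)cc(OCc2ccccc2)c1 | intermediate
8 | (2S)-1-[3,5-bis(benzyloxy)phenyl]-11-[(2S)-oxiran-2-yl]undecan-2-ol | O[C@@H](CCCCCCCCC[C@H]1CO1)Cc1cc(OCc2ccccc2)cc(OCc2ccccc2)c1 | intermediate
9 | (2S,12R)-1-[3,5-bis(benzyloxy)phenyl]tridecane-2,12-diol | O[C@@H](CCCCCCCCC[C@@H](C)O)Cc1cc(OCc2ccccc2)cc(OCc2ccccc2)c1 | intermediate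
10 | (2S,12R)-1-[3,5-bis(benzyloxy)phenyl]tridecane-2,12-diyl diacetate | CC(=O)O[C@@H](CCCCCCCCC[C@@H](C)OC(C)=O)Cc1cc(OCc2ccccc2)cc(OCc2ccccc2)c1 | intermediate
11 | N-{2,4-bis(benzyloxy)-6-[(2S,12R)-2,12-diacetoxytridecyl]benzylidene}-N-methylmethanaminium chloride | CC(=O)O[C@@H](CCCCCCCCC[C@@H](C)OC(C)=O)Cc1cc(OCc2ccccc2)cc(OCc2ccccc2)c1C=[N+](C)C.[Cl-] | intermediate
12 | (2S,12R)-1-[3,5-bis(benzyloxy)-2-formylphenyl]tridecane-2,12-diyl diacetate | CC(=O)O[C@@H](CCCCCCCCC[C@@H](C)OC(C)=O)Cc1cc(OCc2ccccc2)cc(OCc2ccccc2)c1C=O | intermediate
13 | 2,4-bis(benzyloxy)-6-[(2S,12R)-2,12-diacetoxytridecyl]benzoic acid | CC(=O)O[C@@H](CCCCCCCCC[C@@H](C)OC(C)=O)Cc1cc(OCc2ccccc2)cc(OCc2ccccc2)c1C(=O)O | intermediate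
14 | 2,4-dihydroxy-6-[(2S,12R)-2,12-diacetoxytridecyl]benzoic acid | CC(=O)O[C@@H](CCCCCCCCC[C@@H](C)OC(C)=O)Cc1cc(O)cc(O)c1C(=O)O | target

## Step count and least certain steps

Total step count: 9. Longest linear sequence: 9 steps (1 to 14). Compound 6 enters in step 4, where its Grignard reagent 7 is made and used in the same operation.

**Step 2 (key step).** The most likely failures are:
- incomplete double addition if the titre of 2 contains mono-Grignard ends;
- opening of 3 by bromide ion from the magnesium salts instead of by carbon;
- premature closure of the chlorohydrin alkoxide followed by a second alkylation, which would give oligomers.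

The fallback sets out from 3 and changes the carbanion from an sp3 magnesium/copper species to an sp lithium acetylide. Hepta-1,6-diyne F1 would be doubly deprotonated (n-BuLi, THF, −78 °C), activated with BF3·OEt2 and treated with 3. This should give (2S,12S)-1,13-dichlorotrideca-4,9-diyne-2,12-diol F2 by opening at the epoxide CH2, with the stereocentres again spectators. Hydrogenation of both triple bonds (H2, PtO2, EtOAc) would then return to the route at 4.

**Step 4.** The most likely failures are over-arylation at both ends, consumption of the aryl reagent in homocoupling, and competing opening of the epoxide by bromide ion. Each of these wastes the more valuable partner. The fallback sets out from 5 and inverts the order of the two openings, so that the statistical step uses hydride. A substoichiometric amount of LiEt3BH (about one third of an equivalent, THF, 0 °C) should give (2R)-11-[(2S)-oxiran-2-yl]undecan-2-ol F3, with unreacted 5 recycled. F3 would then be opened with an excess of 7 and catalytic CuI, and the sequence comes back at 9.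

**Step 7.** The most likely failures are formylation at the position between the two benzyloxy groups, and acid-promoted loss of the benzyl group next to the new formyl group. The fallback sets out from 10 and installs the carboxyl carbon through a halogen. Bromination with NBS (MeCN, 0 °C), which in 3,5-dialkoxy-alkylbenzenes goes ortho to the alkyl group, should give (2S,12R)-1-[3,5-bis(benzyloxy)-2-bromophenyl]tridecane-2,12-diyl diacetate F4. Palladium-catalysed benzyloxycarbonylation (Pd(OAc)2, Xantphos, CO 1 atm, BnOH, Et3N, toluene, 90 °C) would give benzyl 2,4-bis(benzyloxy)-6-[(2S,12R)-2,12-diacetoxytridecyl]benzoate F5. Hydrogenolysis of all three benzyl groups (H2, Pd/C) comes back at 14 and bypasses 12 and 13.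

**Step 9.** The most likely failures are sluggish cleavage of the hindered, hydrogen-bonded ether next to the carboxyl group and, if the reaction is then forced, decarboxylation or cyclisation of the acid onto C2' with loss of acetic acid. The fallback sets out from 12 and removes the benzyl groups before the acid exists. BCl3 with pentamethylbenzene (CH2Cl2, −78 °C) should give (2S,12R)-1-(2-formyl-3,5-dihydroxyphenyl)tridecane-2,12-diyl diacetate F6. Buffered chlorite oxidation (NaClO2, NaH2PO4, sulfamic acid as hypochlorite scavenger, aqueous t-BuOH, 0 °C) would then come back at 14 in a mild final step.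

## Further compounds

F1 | step 2 | hepta-1,6-diyne | C#CCCCC#C
F2 | step 2 | (2S,12S)-1,13-dichlorotrideca-4,9-diyne-2,12-diol | ClC[C@@H](O)CC#CCCCC#CC[C@@H](CCl)O
F3 | step 4 | (2R)-11-[(2S)-oxiran-2-yl]undecan-2-ol | C[C@@H](O)CCCCCCCCC[C@H]1CO1
F4 | step 7 | (2S,12R)-1-[3,5-bis(benzyloxy)-2-bromophenyl]tridecane-2,12-diyl diacetate | CC(=O)O[C@@H](CCCCCCCCC[C@@H](C)OC(C)=O)Cc1cc(OCc2ccccc2)cc(OCc2ccccc2)c1Br
F5 | step 7 | benzyl 2,4-bis(benzyloxy)-6-[(2S,12R)-2,12-diacetoxytridecyl]benzoate | CC(=O)O[C@@H](CCCCCCCCC[C@@H](C)OC(C)=O)Cc1cc(OCc2ccccc2)cc(OCc2ccccc2)c1C(=O)OCc1ccccc1
F6 | step 9 | (2S,12R)-1-(2-formyl-3,5-dihydroxyphenyl)tridecane-2,12-diyl diacetate | CC(=O)O[C@@H](CCCCCCCCC[C@@H](C)OC(C)=O)Cc1cc(O)cc(O)c1C=O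
A1 | alternative 1 | benzyl (5S,15R)-5,15-diacetoxyhexadec-2-ynoate | CC(=O)O[C@@H](CCCCCCCCC[C@@H](C)OC(C)=O)CC#CC(=O)OCc1ccccc1
A2 | alternative 1 | 1-methoxy-1,3-bis(trimethylsilyloxy)buta-1,3-diene | COC(O[Si](C)(C)C)=CC(=C)O[Si](C)(C)C
A3 | alternative 1 | benzyl 6-[(2S,12R)-2,12-diacetoxytridecyl]-2,4-dihydroxybenzoate | CC(=O)O[C@@H](CCCCCCCCC[C@@H](C)OC(C)=O)Cc1cc(O)cc(O)c1C(=O)OCc1ccccc1
A4 | alternative 2 | 6-[(6S,16R)-6,16-bis(tert-butyldimethylsilyloxy)-2,4-dioxoheptadecyl]-2,2-dimethyl-4H-1,3-dioxin-4-one | CC(C)(C)[Si](C)(C)O[C@@H](CCCCCCCCC[C@@H](C)O[Si](C)(C)C(C)(C)C)CC(=O)CC(=O)CC1=CC(=O)OC(C)(C)O1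
A5 | alternative 2 | benzyl (9S,19R)-9,19-bis(tert-butyldimethylsilyloxy)-3,5,7-trioxoicosanoate | CC(C)(C)[Si](C)(C)O[C@@H](CCCCCCCCC[C@@H](C)O[Si](C)(C)C(C)(C)C)CC(=O)CC(=O)CC(=O)CC(=O)OCc1ccccc1
A6 | alternative 2 | benzyl 6-[(2S,12R)-2,12-bis(tert-butyldimethylsilyloxy)tridecyl]-2,4-dihydroxybenzoate | CC(C)(C)[Si](C)(C)O[C@@H](CCCCCCCCC[C@@H](C)O[Si](C)(C)C(C)(C)C)Cc1cc(O)cc(O)c1C(=O)OCc1ccccc1
A7 | alternative 3 | benzyl 4-(benzyloxy)-6-[(2S,12R)-2,12-diacetoxytridecyl]-2-oxo-2H-pyran-5-carboxylate | CC(=O)O[C@@H](CCCCCCCCC[C@@H](C)OC(C)=O)CC1=C(C(=O)OCc2ccccc2)C(OCc2ccccc2)=CC(=O)O1
A8 | alternative 3 | 1,1-bis(trimethylsilyloxy)ethene | C=C(O[Si](C)(C)C)O[Si](C)(C)C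
A9 | alternative 3 | benzyl 2-(benzyloxy)-6-[(2S,12R)-2,12-diacetoxytridecyl]-4-hydroxybenzoate | CC(=O)O[C@@H](CCCCCCCCC[C@@H](C)OC(C)=O)Cc1cc(O)cc(OCc2ccccc2)c1C(=O)OCc1ccccc1
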